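The route rests on cutting the side chain between its second CH2 group and the vinylic CH of the E-trisubstituted alkene. The feature exploited is that the oxepine C5=C6 double bond and the two chain carbons attached to C6 form a latent 6-vinyl-2,3,4,7-tetrahydrooxepine. That diene is the direct product of ring-closing enyne metathesis. In one operation 9-BBN hydroborates only the exocyclic vinyl terminus of this conjugated diene. A B-alkyl Suzuki–Miyaura coupling then joins the borane to an (E)-iodoalkenyl p-coumarate with retention of geometry. The diene precursor already carries the aryl ketone, the ester and the (R) quaternary carbon, which is set by a copper–bis(oxazoline) Mukaiyama aldol.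

Key step: step 11

Remark on the chemistry: the sense of induction in step 5 is assigned from the square-planar chelate model of the copper–bis(oxazoline)–keto ester complex, in which the (S,S)-ligand opens the si face and the (R,R)-ligand the re face; should the adduct prove to be (S), the (S,S)-ligand is used instead.

Step 1
Reactants: 1 2',5'-dihydroxyacetophenone
Product: 2 2',5'-bis(triisopropylsilyloxy)acetophenone
Conditions: TIPSOTf (2.3 equiv), 2,6-lutidine (3 equiv), CH2Cl2, 0 °C to rt
Reagents that add atoms: triisopropylsilyl triflate CC(C)[Si](C(C)C)(C(C)C)OS(=O)(=O)C(F)(F)F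
Why: Phenol silylation with a silyl triflate and a hindered pyridine base is strong enough to cap the hydrogen-bonded ortho-phenol as well, and the bulky silyl ethers should outlast the Lewis acid, silver, ruthenium and aqueous phosphate steps yet fall to fluoride.

Step 2
Reactants: 2 2',5'-bis(triisopropylsilyloxy)acetophenone
Product: 3 trimethylsilyl enol ether of 2
Conditions: TMSOTf (1.2 equiv), Et3N (2 equiv), CH2Cl2, 0 °C
Reagents that add atoms: trimethylsilyl triflate C[Si](C)(C)OS(=O)(=O)C(F)(F)F
Why: Soft enolisation of the methyl ketone gives the only possible, terminal enol silane, which is the nucleophile needed for the Mukaiyama aldol.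

Step 3
Reactants: 4 oxalyl chloride, 5 2-(trimethylsilyl)ethanol
Product: 6 bis[2-(trimethylsilyl)ethyl] oxalate
Conditions: 5 (2.1 equiv), pyridine (2.5 equiv), CH2Cl2, 0 °C to rt
Reagents that add atoms: none
Why: Double esterification of the diacid chloride installs from the outset the fluoride-labile ester that will later release the free acid of the target.

Step 4
Reactants: 6 bis[2-(trimethylsilyl)ethyl] oxalate, 7 but-3-enylmagnesium bromide
Product: 8 2-(trimethylsilyl)ethyl 2-oxohex-5-enoate
Conditions: 7 added to 6 (1.3 equiv), THF/Et2O, −78 °C; 1 M HCl quench at −78 °C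
Reagents that add atoms: none
Why: Mono-addition of a Grignard reagent to a dialkyl oxalate stops at the magnesium hemiketal at low temperature, and this releases the α-keto ester only on acidic quench.

Step 5
Reactants: 3 trimethylsilyl enol ether of 2, 8 2-(trimethylsilyl)ethyl 2-oxohex-5-enoate
Product: 10 2-(trimethylsilyl)ethyl (R)-2-hydroxy-2-{2-oxo-2-[2,5-bis(triisopropylsilyloxy)phenyl]ethyl}hex-5-enoate, via aldol trimethylsilyl ether 9 (not isolated)
Conditions: Cu(OTf)2 (10 mol%), (R,R)-t-Bu-box = 2,2'-(propane-2,2-diyl)bis[(4R)-4-tert-butyl-4,5-dihydrooxazole] (11 mol%), THF, −78 °C; then 1 M HCl, THF, 0 °C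
Reagents that add atoms: none
Why: In this catalytic enantioselective Mukaiyama aldol addition to an α-keto ester, 8 chelates the square-planar divalent copper centre through its ketone and ester oxygens, the tert-butyl groups of the (R,R)-ligand block the si face, attack of 3 on the re face sets the (R) tertiary carbinol, and silyl transfer gives 9, which dilute acid cleaves without touching the aryl silyl ethers.

Step 6
Reactants: 10 (R)-aldol alcohol, 11 propargyl bromide
Product: 13 2-(trimethylsilyl)ethyl (R)-2-{2-oxo-2-[2,5-bis(triisopropylsilyloxy)phenyl]ethyl}-2-(prop-2-ynyloxy)hex-5-enoate, via prop-2-ynyl triflate 12 (not isolated)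
Conditions: 11 (4 equiv), AgOTf (4 equiv), 2,6-di-tert-butyl-4-methylpyridine (5 equiv), 4 Å MS, CH2Cl2, 0 °C to rt, dark
Reagents that add atoms: none
Why: In this silver-triflate-promoted Williamson-type etherification, AgOTf turns 11 into the very electrophilic triflate 12, which alkylates the hindered tertiary hydroxyl while the non-nucleophilic pyridine only takes up TfOH, so no alkoxide or enolate forms and retro-aldol cleavage, C-alkylation and racemisation of the β-hydroxy ketone are avoided.

Step 7
Reactants: 13 (R)-propargyl ether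
Product: 14 2-(trimethylsilyl)ethyl (R)-2-{2-oxo-2-[2,5-bis(triisopropylsilyloxy)phenyl]ethyl}-6-vinyl-2,3,4,7-tetrahydrooxepine-2-carboxylate
Conditions: second-generation Grubbs catalyst (H2IMes)(PCy3)Cl2Ru=CHPh (5 mol%), ethene (1 atm), CH2Cl2 (5 mM), 40 °C
Reagents that add atoms: none
Why: In this exo-mode ring-closing enyne metathesis, the alkylidene formed at the butenyl terminus adds to the tethered alkyne and bond reorganisation gives the seven-membered ring with its C5=C6 alkene and the 6-vinyl group, helped by the quaternary carbon in the tether (Thorpe–Ingold effect) and by ethene, which suppresses alkyne oligomerisation and diene dimerisation.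

Step 8
Reactants: 15 propargyl alcohol
Product: 17 (E)-3-iodo-2-methylprop-2-en-1-ol, via alkenylalane 16 (not isolated)
Conditions: AlMe3 (3 equiv), Cp2ZrCl2 (0.25 equiv), CH2Cl2, 0 °C to rt; then iodine, THF, −30 °C; aq K2CO3 work-up
Reagents that add atoms: trimethylaluminium C[Al](C)C; iodine [I][I]
Why: Zirconium-catalysed carboalumination (Negishi) adds methyl and aluminium syn across the alkyne with aluminium at the terminus, and iodinolysis of 16 with retention fixes the E geometry.

Step 9
Reactants: 17 (E)-3-iodo-2-methylprop-2-en-1-ol, 18 p-coumaric acid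
Product: 19 (E)-3-iodo-2-methylallyl (E)-3-(4-hydroxyphenyl)acrylate
Conditions: PPh3 (1.1 equiv), DIAD (1.1 equiv), THF, 0 °C to rt
Reagents that add atoms: none
Why: Mitsunobu esterification is chemoselective for the carboxylic acid, the far more acidic pronucleophile, over the phenol, and it displaces the activated primary allylic alcohol by direct SN2 attack, so both alkene geometries are kept.

Step 10
Reactants: 19 (E)-3-iodo-2-methylallyl (E)-3-(4-hydroxyphenyl)acrylate
Product: 20 (E)-3-iodo-2-methylallyl (E)-3-[4-(triisopropylsilyloxy)phenyl]acrylate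
Conditions: TIPSCl (1.2 equiv), imidazole (2.5 equiv), DMF, rt
Reagents that add atoms: triisopropylsilyl chloride CC(C)[Si](Cl)(C(C)C)C(C)C
Why: Standard phenol silylation removes the acidic and nucleophilic phenol, which would otherwise consume base and could attack a palladium allyl species during the coupling.

Step 11
Reactants: 14 (R)-6-vinyltetrahydrooxepine diene, 20 (E)-iodoalkenyl silyl-protected p-coumarate
Product: 22 fully protected coupling product (tris-triisopropylsilyl ether and 2-(trimethylsilyl)ethyl ester of the target), via B-alkyl-9-BBN borane 21 (not isolated)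
Conditions: 9-BBN dimer (1.05 equiv B–H), THF, 0 °C to rt; then 3 M aq K3PO4 (1.5 equiv), 20 (1.0 equiv), Pd(dppf)Cl2 (5 mol%), AsPh3 (10 mol%), DMF, rt, degassed
Reagents that add atoms: none
Why: 9-BBN adds B–H across the monosubstituted exocyclic vinyl group of diene 14 with boron on the terminal CH2 to give the homoallylic borane 21, aqueous K3PO4 converts it into the hydroxyborate, this transfers its primary alkyl group to the alkenylpalladium iodide formed from 20 and zerovalent palladium, and reductive elimination makes the CH2–CH= bond. The closest known reaction type is the one-pot hydroboration/B-alkyl Suzuki–Miyaura coupling of a terminal alkene with an alkenyl iodide. No ring is closed and no stereocentre is created; the (R) quaternary carbon is remote and untouched, and the E geometry of the new trisubstituted alkene is inherited from 20 because oxidative addition and reductive elimination both proceed with retention. The step needs site selectivity among the vinyl group, the trisubstituted ring alkene and the aryl ketone: the bulk of 9-BBN confines it to the unhindered CH=CH2 terminus, whereas the ketone is shielded by the ortho-triisopropylsilyloxy group and the neopentyl-type CH2, is deactivated by the electron-rich ring, and meets only a marginal excess of B–H. It also needs chemoselectivity on the electrophile, secured because insertion into the C–I bond is far faster than ionisation of the allylic ester, while the wide bite angle of dppf lets reductive elimination outrun beta-hydride elimination. Since the base is largely bound as the borate and the coupling runs at room temperature, the beta-alkoxy ketone (E1cB ring opening) and the aryl silyl ethers should survive.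

Step 12
Reactants: 22 fully protected coupling product
Product: 23 target, (R)-2-[2-(2,5-dihydroxyphenyl)-2-oxoethyl]-6-{(E)-5-[(E)-3-(4-hydroxyphenyl)acryloyloxy]-4-methylpent-3-enyl}-2,3,4,7-tetrahydrooxepine-2-carboxylic acid
Conditions: TBAF (8 equiv), THF, 0 °C to rt, argon; then dilute HCl to pH 3
Reagents that add atoms: none
Why: In one global deprotection, fluoride cleaves the three aryl silyl ethers and fragments the 2-(trimethylsilyl)ethyl ester, the conjugated allylic ester being inert to fluoride and the rapidly freed ortho-phenoxide lowering the acidity of the ketone CH2 so that E1cB opening of the oxepine should not compete.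

Compound list
1 | 2',5'-dihydroxyacetophenone | CC(=O)c1cc(O)ccc1O | starting material
2 | 2',5'-bis(triisopropylsilyloxy)acetophenone | CC(=O)c1cc(O[Si](C(C)C)(C(C)C)C(C)C)ccc1O[Si](C(C)C)(C(C)C)C(C)C | intermediate
3 | {1-[2,5-bis(triisopropylsilyloxy)phenyl]vinyloxy}trimethylsilane | C=C(O[Si](C)(C)C)c1cc(O[Si](C(C)C)(C(C)C)C(C)C)ccc1O[Si](C(C)C)(C(C)C)C(C)C | intermediate
4 | oxalyl chloride | O=C(Cl)C(=O)Cl | starting material
5 | 2-(trimethylsilyl)ethanol | C[Si](C)(C)CCO | starting material
6 | bis[2-(trimethylsilyl)ethyl] oxalate | C[Si](C)(C)CCOC(=O)C(=O)OCC[Si](C)(C)C | intermediate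
7 | but-3-enylmagnesium bromide | C=CCC[Mg]Br | starting material
8 | 2-(trimethylsilyl)ethyl 2-oxohex-5-enoate | C=CCCC(=O)C(=O)OCC[Si](C)(C)C | intermediate
9 | O-trimethylsilyl ether of 10, (R) | C=CCC[C@@](CC(=O)c1cc(O[Si](C(C)C)(C(C)C)C(C)C)ccc1O[Si](C(C)C)(C(C)C)C(C)C)(C(=O)OCC[Si](C)(C)C)O[Si](C)(C)C | intermediate
10 | 2-(trimethylsilyl)ethyl (R)-2-hydroxy-2-{2-oxo-2-[2,5-bis(triisopropylsilyloxy)phenyl]ethyl}hex-5-enoate | C=CCC[C@@](CC(=O)c1cc(O[Si](C(C)C)(C(C)C)C(C)C)ccc1O[Si](C(C)C)(C(C)C)C(C)C)(C(=O)OCC[Si](C)(C)C)O | intermediate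
11 | propargyl bromide | C#CCBr | starting material
12 | prop-2-ynyl triflate | C#CCOS(=O)(=O)C(F)(F)F | intermediate
13 | 2-(trimethylsilyl)ethyl (R)-2-{2-oxo-2-[2,5-bis(triisopropylsilyloxy)phenyl]ethyl}-2-(prop-2-ynyloxy)hex-5-enoate | C=CCC[C@@](CC(=O)c1cc(O[Si](C(C)C)(C(C)C)C(C)C)ccc1O[Si](C(C)C)(C(C)C)C(C)C)(C(=O)OCC[Si](C)(C)C)OCC#C | intermediate
14 | 2-(trimethylsilyl)ethyl (R)-2-{2-oxo-2-[2,5-bis(triisopropylsilyloxy)phenyl]ethyl}-6-vinyl-2,3,4,7-tetrahydrooxepine-2-carboxylate | C=CC1=CCC[C@@](CC(=O)c2cc(O[Si](C(C)C)(C(C)C)C(C)C)ccc2O[Si](C(C)C)(C(C)C)C(C)C)(C(=O)OCC[Si](C)(C)C)OC1 | intermediate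
15 | propargyl alcohol | C#CCO | starting material
16 | (E)-alkenyl(dimethyl)alane dimethylaluminium alkoxide from 15 | C/C(=C\[Al](C)C)CO[Al](C)C | intermediate
17 | (E)-3-iodo-2-methylprop-2-en-1-ol | C/C(=C\I)CO | intermediate
18 | p-coumaric acid, (E)-3-(4-hydroxyphenyl)acrylic acid | O=C(O)/C=C/c1ccc(O)cc1 | starting material
19 | (E)-3-iodo-2-methylallyl (E)-3-(4-hydroxyphenyl)acrylate | C/C(=C\I)COC(=O)/C=C/c1ccc(O)cc1 | intermediate
20 | (E)-3-iodo-2-methylallyl (E)-3-[4-(triisopropylsilyloxy)phenyl]acrylate | C/C(=C\I)COC(=O)/C=C/c1ccc(O[Si](C(C)C)(C(C)C)C(C)C)cc1 | intermediate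
21 | B-[2-(oxepin-6-yl)ethyl]-9-borabicyclo[3.3.1]nonane derived from 14, (R) | C(CC1=CCC[C@@](CC(=O)c2cc(O[Si](C(C)C)(C(C)C)C(C)C)ccc2O[Si](C(C)C)(C(C)C)C(C)C)(C(=O)OCC[Si](C)(C)C)OC1)B1C2CCCC1CCC2 | intermediate
22 | tris(triisopropylsilyl) ether 2-(trimethylsilyl)ethyl ester of the target, (R), both side-chain alkenes E | C/C(=C\CCC1=CCC[C@@](CC(=O)c2cc(O[Si](C(C)C)(C(C)C)C(C)C)ccc2O[Si](C(C)C)(C(C)C)C(C)C)(C(=O)OCC[Si](C)(C)C)OC1)COC(=O)/C=C/c1ccc(O[Si](C(C)C)(C(C)C)C(C)C)cc1 | intermediate
23 | CNP0602535.1 | C/C(=C\CCC1=CCC[C@@](CC(=O)c2cc(O)ccc2O)(C(=O)O)OC1)COC(=O)/C=C/c1ccc(O)cc1 | target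

Total step count: 12. Longest linear sequence: 7 steps (1, 2, 5, 6, 7, 11, 12; the branch 3, 4, 5, 6, 7, 11, 12 is equally long).

Steps most likely to fail

**Risk 1 (step 6).**
- What may go wrong: O-alkylation of the hindered, electron-poor tertiary hydroxyl may be too slow. The triflate may decompose, or alkylation at the carbonyl oxygens may take over.
- Idea of the fallback: the aryl ketone is postponed, so that a classical base-mediated Williamson etherification becomes safe.
- The fallback sets out from keto ester 8. S-tert-butyl thioacetate is converted (LDA, TMSCl) into 1-(tert-butylthio)-1-(trimethylsilyloxy)ethene F1.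
- The catalyst of step 5 adds this to 8 to give the aldol silyl ether F2, which dilute acid hydrolyses to the (R)-thioester alcohol F3.
- Me(MeO)NH·HCl with iPrMgCl gives the Weinreb amide F4. Its amide enolate is too poor a leaving group for retro-aldol cleavage, so NaH and propargyl bromide should give the propargyl ether Weinreb amide F5.
- Bromohydroquinone is silylated to 2-bromo-1,4-bis(triisopropylsilyloxy)benzene F6 and exchanged with n-BuLi to the aryllithium F7.
- F7 is used in 2.2 equivalents because the first equivalent is consumed by the alkyne C–H. It adds to F5 at −78 °C, and the fallback comes back to the route at 13.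

**Risk 2 (step 11).**
- What may go wrong: the aryl ketone may be reduced by 9-BBN in competition with hydroboration. Base-induced E1cB opening of the oxepine during the coupling is also possible.
- Idea of the fallback: both the reducible carbonyl and the acidic CH2 are removed before boron is introduced.
- From 14, TBSOTf and Et3N give the (Z)-tert-butyldimethylsilyl enol ether diene F8.
- 9-BBN gives the enol ether borane F9, and coupling with 20 gives the coupled enol ether F10.
- The fluoride treatment of step 12 also removes the enol silyl group, so the fallback comes back to the route at 23.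

**Risk 3 (step 12).**
- What may go wrong: retro-oxa-Michael ring opening may occur under basic fluoride. Air oxidation of the hydroquinone phenoxide may occur before the slower ester fragmentation is complete.
- Idea of the fallback: the deprotection is staged and avoids basic media.
- From 22, HF·pyridine buffered with pyridine in THF removes the three aryl silyl groups to give the triphenol 2-(trimethylsilyl)ethyl ester F11.
- This ester is then fragmented by acid (TFA, CH2Cl2, 0 °C), and the fallback comes back to the route at 23.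

Further compounds
F1 | step 6 | 1-(tert-butylthio)-1-(trimethylsilyloxy)ethene | C=C(O[Si](C)(C)C)SC(C)(C)C
F2 | step 6 | O-trimethylsilyl ether of F3, (R) | C=CCC[C@@](CC(=O)SC(C)(C)C)(C(=O)OCC[Si](C)(C)C)O[Si](C)(C)C
F3 | step 6 | 2-(trimethylsilyl)ethyl (R)-2-[2-(tert-butylthio)-2-oxoethyl]-2-hydroxyhex-5-enoate | C=CCC[C@@](CC(=O)SC(C)(C)C)(C(=O)OCC[Si](C)(C)C)O
F4 | step 6 | 2-(trimethylsilyl)ethyl (R)-2-hydroxy-2-{2-[methoxy(methyl)amino]-2-oxoethyl}hex-5-enoate | C=CCC[C@@](CC(=O)N(C)OC)(C(=O)OCC[Si](C)(C)C)O
F5 | step 6 | 2-(trimethylsilyl)ethyl (R)-2-{2-[methoxy(methyl)amino]-2-oxoethyl}-2-(prop-2-ynyloxy)hex-5-enoate | C=CCC[C@@](CC(=O)N(C)OC)(C(=O)OCC[Si](C)(C)C)OCC#C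
F6 | step 6 | 2-bromo-1,4-bis(triisopropylsilyloxy)benzene | Brc1cc(O[Si](C(C)C)(C(C)C)C(C)C)ccc1O[Si](C(C)C)(C(C)C)C(C)C
F7 | step 6 | 2,5-bis(triisopropylsilyloxy)phenyllithium | [Li]c1cc(O[Si](C(C)C)(C(C)C)C(C)C)ccc1O[Si](C(C)C)(C(C)C)C(C)C
F8 | step 11 | (Z)-tert-butyldimethylsilyl enol ether of diene 14, (R) | C=CC1=CCC[C@@](/C=C(\O[Si](C)(C)C(C)(C)C)c2cc(O[Si](C(C)C)(C(C)C)C(C)C)ccc2O[Si](C(C)C)(C(C)C)C(C)C)(C(=O)OCC[Si](C)(C)C)OC1
F9 | step 11 | B-alkyl-9-BBN borane derived from F8 | C(CC1=CCC[C@@](/C=C(\O[Si](C)(C)C(C)(C)C)c2cc(O[Si](C(C)C)(C(C)C)C(C)C)ccc2O[Si](C(C)C)(C(C)C)C(C)C)(C(=O)OCC[Si](C)(C)C)OC1)B1C2CCCC1CCC2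
F10 | step 11 | (Z)-tert-butyldimethylsilyl enol ether of 22 | C/C(=C\CCC1=CCC[C@@](/C=C(\O[Si](C)(C)C(C)(C)C)c2cc(O[Si](C(C)C)(C(C)C)C(C)C)ccc2O[Si](C(C)C)(C(C)C)C(C)C)(C(=O)OCC[Si](C)(C)C)OC1)COC(=O)/C=C/c1ccc(O[Si](C(C)C)(C(C)C)C(C)C)cc1
F11 | step 12 | 2-(trimethylsilyl)ethyl ester of the target | C/C(=C\CCC1=CCC[C@@](CC(=O)c2cc(O)ccc2O)(C(=O)OCC[Si](C)(C)C)OC1)COC(=O)/C=C/c1ccc(O)cc1
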